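**Retrosynthetic overview**
1. Target 20 is numbered C1–OH, C2–OMe, C3–H, C4–OMe, C5–H, C6–tricosyl. The strategy rests on the para oxygen pair on C1/C4 of its single benzene ring, with C1 flanked by OMe (C2) and the chain (C6); this is the pattern of a hydroquinone monoether grown from a 3-methoxy-4-oxy-4-alkenylcyclobutenone.
2. 20 ⇐ phenol 17 (C1–O carried as a MOM acetal, C4–OH free) by methylation of C4–OH and acetal cleavage.
3. 17 ⇐ cyclobutenone 14: disconnect arene bond C4–C5 (ketene carbon to alkene CH2) and re-close the four-ring bond C4–C1. This is the Moore ring expansion, and it forms the only ring of the target.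
4. 14 ⇐ MOMCl + carbinol 12 ⇐ pentacos-1-en-2-yllithium 10 (Shapiro; from pentacosan-2-one 4 ⇐ tetracosanoic acid + MeLi) + methyl semisquarate 9 (⇐ dimethyl squarate 7 by hydride reduction, then acid).
5. Ring order: the four-membered ring is bought with the squarate; the benzene ring is made in step 7.

Key step: step 7

Remark on the chemistry: the target has no stereocentre and no stereogenic double bond, so it is one achiral compound and no enantiocontrol is needed. Intermediates 8, 11, 12 and 14 are racemic, and their single centre is destroyed later.

**Step 1**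
Reactants: 1 tetracosanoic acid; 2 methyllithium
Product: 4 pentacosan-2-one, via dilithium pentacosane-2,2-diolate 3 (not isolated)
Conditions: MeLi (2.2 equiv), THF–Et2O, 0 °C → rt; inverse quench into ice-cold 1 M HCl
Reagents that add atoms: methyllithium (2), [Li]C
Why: Ketone synthesis from a carboxylic acid and an organolithium (Gilman–Van Ess reaction): MeLi adds to the lithium carboxylate, and the gem-diolate 3 cannot collapse to the ketone until the acidic quench has destroyed the excess reagent, so over-addition to the tertiary alcohol should be avoided.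

**Step 2**
Reactants: 4 pentacosan-2-one; 5 2,4,6-triisopropylbenzenesulfonohydrazide
Product: 6 N'-[(2E)-pentacosan-2-ylidene]-2,4,6-triisopropylbenzenesulfonohydrazide
Conditions: TrisNHNH2 (1.05 equiv), conc. HCl (cat.), THF–MeOH, rt; crystallisation
Reagents that add atoms: 2,4,6-triisopropylbenzenesulfonohydrazide (5), NNS(=O)(=O)c1c(C(C)C)cc(C(C)C)cc1C(C)C
Why: Acid-catalysed hydrazone condensation, expected to give mainly the E isomer (sulfonamide nitrogen syn to the methyl group), which steers the later metalation to the methyl side; the triisopropylphenyl ring cannot be ortho-lithiated.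

**Step 3**
Reactants: 7 dimethyl squarate
Product: 8 (±)-4-hydroxy-2,3-dimethoxycyclobut-2-en-1-one
Conditions: LiAlH(Ot-Bu)3 (1.05 equiv), THF, −78 → −20 °C; cold pH 7 buffer; used crude
Reagents that add atoms: none
Why: Chemoselective 1,2-reduction of one squarate carbonyl by a bulky alkoxyaluminium hydride; the aluminium alkoxide formed leaves only a deactivated vinylogous ester carbonyl, so reduction should stop after one hydride, and the racemic carbinol centre is erased in step 4.

**Step 4**
Reactants: 8 (±)-4-hydroxy-2,3-dimethoxycyclobut-2-en-1-one
Product: 9 3-methoxycyclobut-3-ene-1,2-dione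
Conditions: conc. aq. HCl (cat.), CH2Cl2, 0 °C → rt; short silica filtration; stored cold
Reagents that add atoms: water, O
Why: Acid-induced dehydrative rearrangement, the same manifold that converts squarate 1,2-adducts into 3-alkoxycyclobutenediones: ionisation of the allylic C4–OH gives a methoxy-stabilised cyclobutenyl cation, water adds at the oxocarbenium carbon C2 and methanol is lost, which unveils the 1,2-dione with H on the ring (semisquarate formation).

**Step 5**
Reactants: 6 N'-[(2E)-pentacosan-2-ylidene]-2,4,6-triisopropylbenzenesulfonohydrazide; 9 3-methoxycyclobut-3-ene-1,2-dione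
Product: 12 (±)-4-hydroxy-3-methoxy-4-(pentacos-1-en-2-yl)cyclobut-2-en-1-one, via pentacos-1-en-2-yllithium 10 (not isolated), via lithium tertiary alkoxide 11 (not isolated)
Conditions: n-BuLi (2.0 equiv, titrated), THF–TMEDA, −78 → 0 °C (N2 loss), re-cool to −78 °C; cannulate into 9 (1.3 equiv), THF, −78 °C; sat. aq. NH4Cl at −78 °C
Reagents that add atoms: none
Why: Shapiro reaction followed by carbonyl 1,2-addition: the hydrazone dianion (metalated at the methyl group syn to N–SO2Ar) loses sulfinate and N2 to give the 2-lithio-1-alkene 10, which attacks the ketone-like C2 carbonyl of 9 (the C1 carbonyl is deactivated as a vinylogous ester) and so places the carbinol next to C–OMe; the new centre is racemic and later becomes an aromatic carbon.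

**Step 6**
Reactants: 12 (±)-4-hydroxy-3-methoxy-4-(pentacos-1-en-2-yl)cyclobut-2-en-1-one; 13 chloromethyl methyl ether
Product: 14 (±)-3-methoxy-4-(methoxymethoxy)-4-(pentacos-1-en-2-yl)cyclobut-2-en-1-one
Conditions: MOMCl (3 equiv), i-Pr2NEt (4 equiv), Bu4NI (cat.), CH2Cl2, 0 °C → rt
Reagents that add atoms: chloromethyl methyl ether (13), COCCl
Why: MOM protection (O-alkylation of the tertiary alcohol by the highly reactive α-halo ether under a non-nucleophilic amine base, with iodide catalysis), mild and cool enough to leave the enol ether and the thermally labile cyclobutenone untouched.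

**Step 7**
Reactants: 14 (±)-3-methoxy-4-(methoxymethoxy)-4-(pentacos-1-en-2-yl)cyclobut-2-en-1-one
Product: 17 3-methoxy-4-(methoxymethoxy)-5-tricosylphenol, via Z-dienylketene 15 (not isolated), via cyclohexa-2,4-dienone 16 (not isolated)
Conditions: degassed p-xylene (0.01 M), Ar, reflux (138 °C)
Reagents that add atoms: none
Why: Moore rearrangement, the thermal ring expansion of 4-alkenyl-4-oxycyclobutenones to hydroquinone derivatives: conrotatory 4π-electrocyclic opening of the bond between the carbonyl carbon and the quaternary carbon of 14 gives dienylketene 15, conjugated through the enol ether to the 1,1-disubstituted alkene. The benzene ring is then closed by a thermal disrotatory 6π-electrocyclisation in which the ketene carbon (target C4) bonds to the alkene CH2 (target C5), giving cyclohexa-2,4-dienone 16, whose CH2 hydrogen shifts to oxygen so that aromatisation makes the sequence irreversible. No stereocentre is created, and the racemic quaternary centre of 14 becomes the aromatic carbon C1. The selectivity needed is torquoselectivity in the ring opening: the oxygen donor on the quaternary carbon rotates outward, as hydroxy, alkoxy and siloxy groups do throughout this reaction class, so the alkenyl group turns inward and sits cis to the ketene, the only geometry that can cyclise. Connectivity then fixes the regiochemistry, since the ketene oxygen emerges as the free C4–OH while the acetal oxygen stays on C1 between the methoxy group and the chain, so the two para oxygens leave the step differentiated. Dilution and exclusion of air are used to suppress trapping of the ketene by the product phenol and oxidation of the electron-rich arene.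

**Step 8**
Reactants: 17 3-methoxy-4-(methoxymethoxy)-5-tricosylphenol; 18 iodomethane
Product: 19 1,5-dimethoxy-2-(methoxymethoxy)-3-tricosylbenzene
Conditions: MeI (3 equiv), K2CO3 (3 equiv), acetone–THF, 50 °C, Ar
Reagents that add atoms: iodomethane (18), CI
Why: Williamson ether synthesis on the only free phenol; the MOM acetal and the aryl methyl ether are inert to carbonate base.

**Step 9**
Reactants: 19 1,5-dimethoxy-2-(methoxymethoxy)-3-tricosylbenzene
Product: 20 2,4-dimethoxy-6-tricosylphenol
Conditions: conc. HCl (cat.), MeOH–THF (1:1), 50 °C, Ar
Reagents that add atoms: none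
Why: Acid-catalysed acetal exchange with methanol (MOM cleavage) frees the C1 phenol as dimethoxymethane is formed; aryl methyl ethers and the alkyl chain are unaffected.

**Compound list**
1 | tetracosanoic acid | CCCCCCCCCCCCCCCCCCCCCCCC(=O)O | starting material
2 | methyllithium | [Li]C | starting material
3 | dilithium pentacosane-2,2-diolate | CCCCCCCCCCCCCCCCCCCCCCCC(C)(O[Li])O[Li] | intermediate (not isolated)
4 | pentacosan-2-one | CCCCCCCCCCCCCCCCCCCCCCCC(C)=O | intermediate
5 | 2,4,6-triisopropylbenzenesulfonohydrazide | NNS(=O)(=O)c1c(C(C)C)cc(C(C)C)cc1C(C)C | starting material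
6 | N'-[(2E)-pentacosan-2-ylidene]-2,4,6-triisopropylbenzenesulfonohydrazide | CCCCCCCCCCCCCCCCCCCCCCC/C(C)=N/NS(=O)(=O)c1c(C(C)C)cc(C(C)C)cc1C(C)C | intermediate
7 | dimethyl squarate (3,4-dimethoxycyclobut-3-ene-1,2-dione) | COC1=C(OC)C(=O)C1=O | starting material
8 | (±)-4-hydroxy-2,3-dimethoxycyclobut-2-en-1-one (racemate) | COC1=C(OC)C(O)C1=O | intermediate
9 | 3-methoxycyclobut-3-ene-1,2-dione (methyl semisquarate) | COC1=CC(=O)C1=O | intermediate
10 | pentacos-1-en-2-yllithium | CCCCCCCCCCCCCCCCCCCCCCCC(=C)[Li] | intermediate (not isolated)
11 | lithium (±)-2-methoxy-4-oxo-1-(pentacos-1-en-2-yl)cyclobut-2-en-1-olate (racemate) | CCCCCCCCCCCCCCCCCCCCCCCC(=C)C1(O[Li])C(OC)=CC1=O | intermediate (not isolated)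
12 | (±)-4-hydroxy-3-methoxy-4-(pentacos-1-en-2-yl)cyclobut-2-en-1-one (racemate) | CCCCCCCCCCCCCCCCCCCCCCCC(=C)C1(O)C(OC)=CC1=O | intermediate
13 | chloromethyl methyl ether | COCCl | starting material
14 | (±)-3-methoxy-4-(methoxymethoxy)-4-(pentacos-1-en-2-yl)cyclobut-2-en-1-one (racemate) | CCCCCCCCCCCCCCCCCCCCCCCC(=C)C1(OCOC)C(OC)=CC1=O | intermediate
15 | (3Z)-3-methoxy-4-(methoxymethoxy)-5-methylideneoctacosa-1,3-dien-1-one (dienylketene) | O=C=C/C(OC)=C(/OCOC)C(=C)CCCCCCCCCCCCCCCCCCCCCCC | intermediate (not isolated)
16 | 3-methoxy-4-(methoxymethoxy)-5-tricosylcyclohexa-2,4-dien-1-one | O=C1C=C(OC)C(OCOC)=C(CCCCCCCCCCCCCCCCCCCCCCC)C1 | intermediate (not isolated)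
17 | 3-methoxy-4-(methoxymethoxy)-5-tricosylphenol | CCCCCCCCCCCCCCCCCCCCCCCc1cc(O)cc(OC)c1OCOC | intermediate
18 | iodomethane | CI | starting material
19 | 1,5-dimethoxy-2-(methoxymethoxy)-3-tricosylbenzene | CCCCCCCCCCCCCCCCCCCCCCCc1cc(OC)cc(OC)c1OCOC | intermediate
20 | 2,4-dimethoxy-6-tricosylphenol (achiral) | CCCCCCCCCCCCCCCCCCCCCCCc1cc(OC)cc(OC)c1O | target

**Totals**
Total step count: 9.
Longest linear sequence: 7 steps (1 → 2 → 5 → 6 → 7 → 8 → 9; the squarate branch 3 → 4 → 5 → … → 9 is equally long).

**Steps most likely to fail**

Step 5. The C25 hydrazone may dissolve poorly at low temperature, so metalation may be incomplete or occur on the chain side, and leftover butyllithium would attack the dione. The sensitive semisquarate may also suffer conjugate or double addition. The fallback generates the same vinyl anion by halogen–lithium exchange and does not use compounds 1–6. It sets out from no numbered intermediate (dione 9 stays as the partner) but from commercial 1-bromodocosane (CCCCCCCCCCCCCCCCCCCCCCBr) and 2,3-dibromopropene (C=C(Br)CBr). Magnesium in THF should give docosylmagnesium bromide F1. Copper(I)-catalysed allylic substitution of F1 on 2,3-dibromopropene should give 2-bromopentacos-1-ene F2. Treating F2 with t-BuLi (2 equiv) in Et2O at −78 °C should deliver vinyllithium 10 free of sulfinate and amine. The fallback comes back to the route at compound 10, which is added to 9 as before to give 12.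

Step 7. The acetal oxygen may rotate inward and give a ketene that cannot cyclise. The ketene may also be intercepted by the acetal oxygen or by product phenol, or may oligomerise, so that material is lost. The fallback runs the ring expansion on the free carbinol, the best-precedented substrate type, and replaces the protecting group by steric differentiation. It sets out from compound 12, which is heated in degassed toluene or p-xylene under argon to give 2-methoxy-6-tricosylbenzene-1,4-diol F3. In F3 the C4–OH has two ortho hydrogens, while the C1–OH is buried between OMe and the tricosyl chain. One equivalent of MeI with K2CO3 in acetone under argon should therefore methylate the exposed C4–OH. The fallback comes back to the route at compound 20.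

Step 6. Alkylation of the hindered tertiary carbinol may be slow, and the hydroxycyclobutenone may degrade by base- or iodide-induced ring opening during the long reaction time. The fallback changes the protecting-group class and the downstream steps. It sets out from compound 12, which is silylated with TESOTf and 2,6-lutidine in CH2Cl2 at −78 °C to give (±)-3-methoxy-4-(pentacos-1-en-2-yl)-4-(triethylsilyloxy)cyclobut-2-en-1-one F4. Thermolysis as in step 7 should give 3-methoxy-5-tricosyl-4-(triethylsilyloxy)phenol F5. The free phenol is methylated under neutral Mitsunobu conditions (MeOH, PPh3, DIAD, THF), which avoids base-induced silyl scrambling, to give (2,4-dimethoxy-6-tricosylphenoxy)triethylsilane F6. TBAF in THF then removes the silyl group, and the fallback comes back to the route at compound 20.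

**Further compounds**
F1 | step 5 | docosylmagnesium bromide | CCCCCCCCCCCCCCCCCCCCCC[Mg]Br
F2 | step 5 | 2-bromopentacos-1-ene | C=C(Br)CCCCCCCCCCCCCCCCCCCCCCC
F3 | step 7 | 2-methoxy-6-tricosylbenzene-1,4-diol | CCCCCCCCCCCCCCCCCCCCCCCc1cc(O)cc(OC)c1O
F4 | step 6 | (±)-3-methoxy-4-(pentacos-1-en-2-yl)-4-(triethylsilyloxy)cyclobut-2-en-1-one | CCCCCCCCCCCCCCCCCCCCCCCC(=C)C1(O[Si](CC)(CC)CC)C(OC)=CC1=O
F5 | step 6 | 3-methoxy-5-tricosyl-4-(triethylsilyloxy)phenol | CCCCCCCCCCCCCCCCCCCCCCCc1cc(O)cc(OC)c1O[Si](CC)(CC)CC
F6 | step 6 | (2,4-dimethoxy-6-tricosylphenoxy)triethylsilane | CCCCCCCCCCCCCCCCCCCCCCCc1cc(OC)cc(OC)c1O[Si](CC)(CC)CC
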